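**Plan**

1. Numbering: C1 carries the dienoic acid chain (C1' = CO2H … C6' on C1), C2 the 2-oxopropyl group, C3 a methyl, then C4, C4a, C5, C6 (CH3), C7 (C=O), C8 (CH3), C8a. Ring A = C1–C4/C4a/C8a; ring B = C4a–C8a.
2. Retrosynthetic cuts, in order: C1' acid ← allylic alcohol; C2–CH2C(O)CH3 ← C2–CHO (Wittig); C7–C8 of ring B; C1–C6' and C8a–C8 (alkenyl and acetyl added trans across one C=C of a benzene ring); C4' quaternary carbon ← 1,2-shift in a Sharpless epoxide.
3. Forward: two fragments (arene–Cr(CO)3 hydrazone 11, alkenyl iodide 20). Ring A is made from the benzene ring by a dearomatising trans carbo-acylation (step 14); ring B closes second through C7–C8 (step 17); then C8 deoxygenation and equilibration, the 2-oxopropyl group and the acid.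
4. Enabling feature: in ring B the C7 ketone lies between two enolisable methine carbons, C6 and C8, whose methyls are both equatorial and trans to the C8a–C1 bond. An acyloin-type union of a C7 aldehyde with a C8 acetyl carbonyl therefore needs no stereocontrol: the C8 oxygen is excised, and C6/C8 are funnelled to one isomer against the non-enolisable C8a.
5. Stereochemistry: C4' from Sharpless epoxidation and a stereospecific anti 1,2-shift; C1 and C8a from the planar chirality of the chromium complex (nucleophile exo, acetyl endo); C6 and C8 by thermodynamic equilibration; 5'E from syn carboalumination, 2'E from Horner–Wadsworth–Emmons olefination.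

Key step: step 17

Abbreviations: TBS = tert-butyldimethylsilyl; TBDPS = tert-butyldiphenylsilyl; Q = (1E,3S,4E)-6-(TBDPS-oxy)-3-[(TBDPS-oxy)methyl]-2,3-dimethylhexa-1,4-dien-1-yl.

Remark: chromium π-complexes are written in SMILES as ligand and Cr(CO)3 unit joined by a dot, with planar chirality given in the name; the diamine enantiomer whose aminal directs lithiation to the ortho carbon needed for that planar configuration is assigned by a test reaction.

**Route**

Step 1
Reactants: 1 2-methylprop-2-en-1-ol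
Product: 2 tert-butyl(dimethyl)[(2-methylprop-2-en-1-yl)oxy]silane
Conditions: TBSCl, imidazole, CH2Cl2, 0 °C to rt
Reagents that add atoms: tert-butyldimethylsilyl chloride, CC(C)(C)[Si](C)(C)Cl
Why: Silylation of the primary alcohol masks the future C7 oxygen as an ether that survives the organolithium steps.

Step 2
Reactants: 2 tert-butyl(dimethyl)[(2-methylprop-2-en-1-yl)oxy]silane; 3 4-bromobenzaldehyde
Product: 5 4-[3-(TBS-oxy)-2-methylpropyl]benzaldehyde (racemic), via B-alkyl-9-BBN 4 (not isolated)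
Conditions: 9-BBN, THF, rt; then 3, PdCl2(dppf) (3 mol%), aq. K3PO4, DMF, 50 °C
Reagents that add atoms: none
Why: Anti-Markovnikov hydroboration of the 1,1-disubstituted alkene followed by B-alkyl Suzuki–Miyaura coupling joins the sp3 chain to the ring and tolerates the aldehyde; the new methine (future C6) is deliberately left racemic because it is equilibrated in step 18.

Step 3
Reactants: 5 4-[3-(TBS-oxy)-2-methylpropyl]benzaldehyde
Product: 6 trans-2-{4-[3-(TBS-oxy)-2-methylpropyl]phenyl}-1,3-dimethyloctahydro-1H-benzimidazole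
Conditions: trans-N,N'-dimethylcyclohexane-1,2-diamine (enantiomer that gives the planar configuration of 10), 4 Å molecular sieves, Et2O, rt
Reagents that add atoms: trans-N,N'-dimethylcyclohexane-1,2-diamine, CNC1CCCCC1NC
Why: Condensation of the aldehyde with the C2-symmetric secondary diamine gives the chiral aminal (no new stereocentre) that will differentiate the two ortho positions.

Step 4
Reactants: 6 aminal
Product: 7 tricarbonyl(η6-aryl ring of 6)chromium
Conditions: Cr(CO)6, Bu2O/THF (10:1), reflux, dark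
Reagents that add atoms: hexacarbonylchromium, O=C=[Cr](=C=O)(=C=O)(=C=O)(=C=O)=C=O
Why: Thermal arene complexation gives the η6-arene tricarbonylchromium complex, which activates the ring for directed lithiation and later nucleophilic addition; the para-disubstituted ring has no planar chirality at this stage.

Step 5
Reactants: 7 tricarbonyl(η6-aryl ring of 6)chromium
Product: 10 tricarbonyl{η6-2-methyl-4-[3-(TBS-oxy)-2-methylpropyl]benzaldehyde}chromium (planar-chiral: with ring locants 1→2→3 running clockwise, Cr(CO)3 faces the viewer), via ortho-lithiated aminal complex 8 (not isolated), via ortho-methylated aminal complex 9 (not isolated)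
Conditions: n-BuLi, THF, −30 °C; MeI, −78 °C to rt; then 1 M aq. HCl, Et2O, 0 °C, short contact
Reagents that add atoms: iodomethane, CI; water, O
Why: Aminal-nitrogen-directed ortho-lithiation of the chromium-activated ring selects one of the two diastereotopic ortho carbons, so methylation and mild hydrolysis should give the aldehyde complex with planar chirality set by the diamine (directed ortho-metalation of a chiral benzaldehyde aminal complex).

Step 6
Reactants: 10 planar-chiral aldehyde complex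
Product: 11 tricarbonyl{η6-(E)-1,1-dimethyl-2-{2-methyl-4-[3-(TBS-oxy)-2-methylpropyl]benzylidene}hydrazine}chromium (same planar chirality)
Conditions: Me2NNH2, MgSO4, CH2Cl2, rt
Reagents that add atoms: 1,1-dimethylhydrazine, CN(C)N
Why: Hydrazone formation installs a conjugated, lithium-coordinating acceptor that directs the ortho addition in step 14 and afterwards serves as a non-acidifying mask of the C2 aldehyde.

Step 7
Reactants: 12 (E)-3-methylpent-2-en-4-yn-1-ol
Product: 13 [(2S,3S)-3-ethynyl-3-methyloxiran-2-yl]methanol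
Conditions: Ti(OiPr)4 (10 mol%), L-(+)-diethyl tartrate (12 mol%), t-BuOOH, 4 Å molecular sieves, CH2Cl2, −20 °C
Reagents that add atoms: tert-butyl hydroperoxide, CC(C)(C)OO
Why: Sharpless asymmetric epoxidation with the L-(+)-tartrate delivers oxygen to the same enantioface as in geraniol, which corresponds to the (2S,3S)-epoxide.

Step 8
Reactants: 13 epoxy alcohol
Product: 14 tert-butyl{[(2S,3S)-3-ethynyl-3-methyloxiran-2-yl]methoxy}diphenylsilane
Conditions: TBDPSCl, imidazole, CH2Cl2, 0 °C to rt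
Reagents that add atoms: tert-butyldiphenylsilyl chloride, CC(C)(C)[Si](Cl)(c1ccccc1)c1ccccc1
Why: Silylation gives the epoxy silyl ether needed for the rearrangement and places a robust ether on the oxygen that ends as the free CH2OH of the target.

Step 9
Reactants: 14 epoxy silyl ether
Product: 15 (S)-2-[(TBDPS-oxy)methyl]-2-methylbut-3-ynal
Conditions: MeAl(OAr)2 (Ar = 4-bromo-2,6-di-tert-butylphenyl, 2 equiv), CH2Cl2, −78 °C
Reagents that add atoms: none
Why: Lewis-acid opening of the epoxide at the tertiary propargylic carbon with concerted anti 1,2-shift of the silyloxymethyl group (organoaluminium-promoted epoxy silyl ether rearrangement, semipinacol type) should transfer the epoxide chirality to the new quaternary carbon with inversion, giving the (S)-aldehyde.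

Step 10
Reactants: 15 quaternary aldehyde
Product: 16 ethyl (S,E)-4-[(TBDPS-oxy)methyl]-4-methylhex-2-en-5-ynoate
Conditions: (EtO)2P(O)CH2CO2Et, NaH, THF, 0 °C to rt
Reagents that add atoms: triethyl phosphonoacetate, CCOC(=O)CP(=O)(OCC)OCC
Why: Horner–Wadsworth–Emmons olefination of the non-enolisable aldehyde should give the (E)-enoate that carries C1'–C3'.

Step 11
Reactants: 16 enoate
Product: 17 (S,E)-4-[(TBDPS-oxy)methyl]-4-methylhex-2-en-5-yn-1-ol
Conditions: i-Bu2AlH, CH2Cl2, −78 °C
Reagents that add atoms: none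
Why: 1,2-Reduction of the enoate with i-Bu2AlH gives the allylic alcohol, an organolithium-stable precursor of the acid.

Step 12
Reactants: 17 allylic alcohol
Product: 18 (S,E)-1-(TBDPS-oxy)-4-[(TBDPS-oxy)methyl]-4-methylhex-2-en-5-yne
Conditions: TBDPSCl, imidazole, CH2Cl2, rt
Reagents that add atoms: tert-butyldiphenylsilyl chloride, CC(C)(C)[Si](Cl)(c1ccccc1)c1ccccc1
Why: Silylation protects the allylic alcohol so that both side-chain oxygens survive the later organolithium and oxidation steps.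

Step 13
Reactants: 18 bis-silyl enyne
Product: 20 (1E,3S,4E)-6-(TBDPS-oxy)-3-[(TBDPS-oxy)methyl]-1-iodo-2,3-dimethylhexa-1,4-diene, via alkenyldimethylalane 19 (not isolated)
Conditions: Me3Al, Cp2ZrCl2 (0.3 equiv), H2O (cat.), CH2Cl2, −20 °C to rt; then iodine, THF, −30 °C
Reagents that add atoms: trimethylaluminium, C[Al](C)C; iodine, II
Why: Zirconium-catalysed Negishi carboalumination adds methyl and aluminium syn across the terminal alkyne with methyl on the internal carbon, and iodinolysis with retention gives the (E)-iodide that fixes the C5'=C6' geometry.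

Step 14
Reactants: 20 alkenyl iodide; 11 hydrazone chromium complex
Product: 23 1-[(1S,6S)-2-[3-(TBS-oxy)-2-methylpropyl]-5-[(E)-(2,2-dimethylhydrazinylidene)methyl]-4-methyl-6-Q-cyclohexa-2,4-dien-1-yl]ethan-1-one (trans), via alkenyllithium 21 (not isolated), via lithium cyclohexadienyl chromate adduct 22 (not isolated)
Conditions: 20, t-BuLi (2.1 equiv), Et2O, −78 °C; add to 11, THF, −78 °C; then MeI, HMPA, CO (4 bar), −78 °C to rt
Reagents that add atoms: iodomethane, CI; carbon monoxide, [C-]#[O+]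
Why: The alkenyllithium from iodine–lithium exchange, guided by the hydrazone nitrogen, should add to the only free ortho carbon anti to chromium, and methylation at the metal, CO insertion and endo migration of the acetyl group to the neighbouring ring carbon complete a trans carbo-acylation of one arene C=C bond (nucleophile addition/electrophile trapping on an arene–Cr(CO)3 complex), so the planar chirality of 11 sets C1 and C8a and ring A appears with its diene in place.

Step 15
Reactants: 23 dearomatised ketone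
Product: 24 1-[(1S,6S)-5-[(E)-(2,2-dimethylhydrazinylidene)methyl]-2-(3-hydroxy-2-methylpropyl)-4-methyl-6-Q-cyclohexa-2,4-dien-1-yl]ethan-1-one
Conditions: HF·pyridine, pyridine, THF, 0 °C
Reagents that add atoms: none
Why: Buffered HF·pyridine cleaves the primary TBS ether much faster than the two primary TBDPS ethers, freeing only the future C7 oxygen.

Step 16
Reactants: 24 primary alcohol
Product: 25 3-[(5S,6S)-6-acetyl-4-[(E)-(2,2-dimethylhydrazinylidene)methyl]-3-methyl-5-Q-cyclohexa-1,3-dien-1-yl]-2-methylpropanal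
Conditions: Dess–Martin periodinane, NaHCO3, CH2Cl2, 0 °C
Reagents that add atoms: none
Why: Buffered Dess–Martin oxidation gives the aldehyde under non-basic conditions that spare the enolisable acetyl group and the hydrazone.

Step 17
Reactants: 25 keto aldehyde
Product: 26 (1S,8aS)-2-[(E)-(2,2-dimethylhydrazinylidene)methyl]-8-hydroxy-3,6,8-trimethyl-1-Q-5,6,8,8a-tetrahydronaphthalen-7(1H)-one (mixture of isomers at C6 and C8)
Conditions: 2-(pentafluorophenyl)-6,7-dihydro-5H-pyrrolo[2,1-c][1,2,4]triazol-2-ium tetrafluoroborate (15 mol%), Et3N (15 mol%), THF, 25 °C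
Reagents that add atoms: none
Why: The triazolylidene adds to the C7 aldehyde and proton transfer gives the Breslow enaminol, an acyl-anion equivalent whose carbon attacks the C8 methyl ketone; release of the carbene leaves the C7 ketone and a C8 tertiary carbinol. The closest known reaction type is the carbene-catalysed intramolecular crossed aldehyde–ketone benzoin cyclisation that converts 1,6-keto aldehydes into 2-hydroxy-2-methylcyclohexanones. Ring B is the only ring closed, in a 6-exo-trig mode onto the ketone carbonyl, with the two reacting chains held on adjacent carbons (C4a, C8a) of ring A. The new C8 carbinol centre is formed without control and C6 may epimerise through the aldehyde, which is harmless because the C8 oxygen is removed in step 18 and both centres are then set thermodynamically against C8a. The step needs chemoselectivity for umpolung of the aliphatic aldehyde over aldol closure through the C8a enolate and over double-bond migration; this is secured by the weak amine base, by the electron-donating hydrazone (no free conjugated aldehyde, lower C8a–H acidity) and by the fast six-ring closure.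

Step 18
Reactants: 26 α-ketol
Product: 28 (1S,6S,8R,8aR)-2-[(E)-(2,2-dimethylhydrazinylidene)methyl]-3,6,8-trimethyl-1-Q-5,6,8,8a-tetrahydronaphthalen-7(1H)-one, via C6/C8-epimeric ketone mixture 27 (not isolated)
Conditions: SmI2 (3 equiv), THF/MeOH, −78 °C; aqueous work-up; then DBU (0.3 equiv), toluene, 40 °C
Reagents that add atoms: none
Why: SmI2 reductively cleaves the C–O bond α to the ketone (reduction of an α-heterosubstituted ketone) to a samarium enolate that is protonated unselectively, and DBU then epimerises C6 and C8 through the enolates to the all-equatorial cis-2,6-dimethyl ketone, with the non-enolisable C8a as anchor.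

Step 19
Reactants: 28 ketone hydrazone
Product: 29 (1S,6S,8R,8aR)-3,6,8-trimethyl-7-oxo-1-Q-1,5,6,7,8,8a-hexahydronaphthalene-2-carbaldehyde
Conditions: CuCl2, THF/aq. phosphate buffer (pH 7), rt
Reagents that add atoms: water, O
Why: Copper-assisted hydrolysis of the N,N-dimethylhydrazone should free the dienal under near-neutral, non-oxidising conditions once the base-sensitive acetyl stage is past.

Step 20
Reactants: 29 dienal
Product: 30 (1S,6S,8R,8aR)-2-(2-methoxyprop-1-en-1-yl)-3,6,8-trimethyl-1-Q-5,6,8,8a-tetrahydronaphthalen-7(1H)-one (E/Z mixture at the enol ether)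
Conditions: (1-methoxyethyl)triphenylphosphonium chloride, KN(SiMe3)2, THF, −78 to 0 °C
Reagents that add atoms: (1-methoxyethyl)triphenylphosphonium chloride, COC(C)[P+](c1ccccc1)(c1ccccc1)c1ccccc1.[Cl-]
Why: Wittig olefination with the α-methoxyalkylidene ylide turns the aldehyde into a methyl enol ether, a masked methyl ketone, and should prefer the aldehyde over the hindered 2,6-dimethylcyclohexanone.

Step 21
Reactants: 30 enol ether
Product: 32 (1S,6S,8R,8aR)-1-[(1E,3S,4E)-6-hydroxy-3-(hydroxymethyl)-2,3-dimethylhexa-1,4-dien-1-yl]-3,6,8-trimethyl-2-(2-oxopropyl)-5,6,8,8a-tetrahydronaphthalen-7(1H)-one, via enol ether diol 31 (not isolated)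
Conditions: HF·pyridine, pyridine, THF, 0 °C to rt; then aq. oxalic acid, THF, 0 °C
Reagents that add atoms: water, O
Why: Fluoride cleaves both TBDPS ethers, and mild acid hydrolyses the enol ether by kinetic protonation at the carbon next to the oxocarbenium centre, which should give the β,γ-unsaturated 2-oxopropyl ketone without moving the diene.

Step 22
Reactants: 32 diol diketone
Product: 33 (2E,4S,5E)-4-(hydroxymethyl)-4,5-dimethyl-6-[(1S,6S,8R,8aR)-3,6,8-trimethyl-7-oxo-2-(2-oxopropyl)-1,5,6,7,8,8a-hexahydronaphthalen-1-yl]hexa-2,5-dienal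
Conditions: MnO2, CH2Cl2, rt
Reagents that add atoms: none
Why: MnO2 oxidises the allylic primary alcohol selectively and should leave the neopentyl primary alcohol untouched.

Step 23
Reactants: 33 enal
Product: 34 (2E,4S,5E)-4-(hydroxymethyl)-4,5-dimethyl-6-[(1S,6S,8R,8aR)-3,6,8-trimethyl-7-oxo-2-(2-oxopropyl)-1,5,6,7,8,8a-hexahydronaphthalen-1-yl]hexa-2,5-dienoic acid
Conditions: NaClO2, NaH2PO4, 2-methyl-2-butene, t-BuOH/H2O, 0 °C to rt
Reagents that add atoms: sodium chlorite, [Na+].[O-]Cl=O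
Why: Pinnick oxidation converts the enal into the acid under buffered conditions that tolerate the free alcohol, both ketones and the alkenes (hypochlorite is scavenged by the alkene additive).

**Compound list**

1 | 2-methylprop-2-en-1-ol | CC(=C)CO | starting material
2 | tert-butyl(dimethyl)[(2-methylprop-2-en-1-yl)oxy]silane | CC(=C)CO[Si](C)(C)C(C)(C)C | intermediate
3 | 4-bromobenzaldehyde | O=Cc1ccc(Br)cc1 | starting material
4 | 9-[3-(TBS-oxy)-2-methylpropyl]-9-borabicyclo[3.3.1]nonane (racemic) | CC(CO[Si](C)(C)C(C)(C)C)CB1C2CCCC1CCC2 | intermediate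
5 | 4-[3-(TBS-oxy)-2-methylpropyl]benzaldehyde (racemic) | O=Cc1ccc(CC(C)CO[Si](C)(C)C(C)(C)C)cc1 | intermediate
6 | trans-2-{4-[3-(TBS-oxy)-2-methylpropyl]phenyl}-1,3-dimethyloctahydro-1H-benzimidazole (from one diamine enantiomer; the structures of the diamine, 6–9 and F1 do not show its hand) | CN1C2CCCCC2N(C)C1c1ccc(CC(C)CO[Si](C)(C)C(C)(C)C)cc1 | intermediate
7 | tricarbonyl(η6-aryl ring of 6)chromium | CN1C2CCCCC2N(C)C1c1ccc(CC(C)CO[Si](C)(C)C(C)(C)C)cc1.O=C=[Cr](=C=O)=C=O | intermediate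
8 | ortho-lithiated aminal complex | [Li]c1cc(CC(C)CO[Si](C)(C)C(C)(C)C)ccc1C1N(C)C2CCCCC2N1C.O=C=[Cr](=C=O)=C=O | intermediate
9 | ortho-methylated aminal complex (planar-chiral) | Cc1cc(CC(C)CO[Si](C)(C)C(C)(C)C)ccc1C1N(C)C2CCCCC2N1C.O=C=[Cr](=C=O)=C=O | intermediate
10 | tricarbonyl{η6-2-methyl-4-[3-(TBS-oxy)-2-methylpropyl]benzaldehyde}chromium (ring locants 1→2→3 clockwise, Cr toward the viewer) | Cc1cc(CC(C)CO[Si](C)(C)C(C)(C)C)ccc1C=O.O=C=[Cr](=C=O)=C=O | intermediate
11 | tricarbonyl{η6-(E)-1,1-dimethyl-2-{2-methyl-4-[3-(TBS-oxy)-2-methylpropyl]benzylidene}hydrazine}chromium (same planar chirality) | CN(C)/N=C/c1ccc(CC(C)CO[Si](C)(C)C(C)(C)C)cc1C.O=C=[Cr](=C=O)=C=O | intermediate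
12 | (E)-3-methylpent-2-en-4-yn-1-ol | C#C/C(C)=C/CO | starting material
13 | [(2S,3S)-3-ethynyl-3-methyloxiran-2-yl]methanol | OC[C@@H]1O[C@@]1(C)C#C | intermediate
14 | tert-butyl{[(2S,3S)-3-ethynyl-3-methyloxiran-2-yl]methoxy}diphenylsilane | CC(C)(C)[Si](c1ccccc1)(c1ccccc1)OC[C@@H]1O[C@@]1(C)C#C | intermediate
15 | (S)-2-[(TBDPS-oxy)methyl]-2-methylbut-3-ynal | C#C[C@](C)(C=O)CO[Si](c1ccccc1)(c1ccccc1)C(C)(C)C | intermediate
16 | ethyl (S,E)-4-[(TBDPS-oxy)methyl]-4-methylhex-2-en-5-ynoate | C#C[C@](C)(/C=C/C(=O)OCC)CO[Si](c1ccccc1)(c1ccccc1)C(C)(C)C | intermediate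
17 | (S,E)-4-[(TBDPS-oxy)methyl]-4-methylhex-2-en-5-yn-1-ol | C#C[C@](C)(/C=C/CO)CO[Si](c1ccccc1)(c1ccccc1)C(C)(C)C | intermediate
18 | (S,E)-1-(TBDPS-oxy)-4-[(TBDPS-oxy)methyl]-4-methylhex-2-en-5-yne | C#C[C@](C)(/C=C/CO[Si](c1ccccc1)(c1ccccc1)C(C)(C)C)CO[Si](c1ccccc1)(c1ccccc1)C(C)(C)C | intermediate
19 | (E)-alkenyldimethylalane from 18 | C[Al](C)/C=C(\C)[C@](C)(/C=C/CO[Si](c1ccccc1)(c1ccccc1)C(C)(C)C)CO[Si](c1ccccc1)(c1ccccc1)C(C)(C)C | intermediate
20 | (1E,3S,4E)-6-(TBDPS-oxy)-3-[(TBDPS-oxy)methyl]-1-iodo-2,3-dimethylhexa-1,4-diene | I/C=C(\C)[C@](C)(/C=C/CO[Si](c1ccccc1)(c1ccccc1)C(C)(C)C)CO[Si](c1ccccc1)(c1ccccc1)C(C)(C)C | intermediate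
21 | alkenyllithium Q–Li | [Li]/C=C(\C)[C@](C)(/C=C/CO[Si](c1ccccc1)(c1ccccc1)C(C)(C)C)CO[Si](c1ccccc1)(c1ccccc1)C(C)(C)C | intermediate
22 | lithium cyclohexadienyl chromate adduct (Q exo at the new sp3 carbon) | [Li+].CN(C)[N-]C=C1C(C)=CC(CC(C)CO[Si](C)(C)C(C)(C)C)=C[C@@H]1/C=C(\C)[C@](C)(/C=C/CO[Si](c2ccccc2)(c2ccccc2)C(C)(C)C)CO[Si](c2ccccc2)(c2ccccc2)C(C)(C)C.O=C=[Cr](=C=O)=C=O | intermediate
23 | 1-[(1S,6S)-2-[3-(TBS-oxy)-2-methylpropyl]-5-[(E)-(2,2-dimethylhydrazinylidene)methyl]-4-methyl-6-Q-cyclohexa-2,4-dien-1-yl]ethan-1-one | CN(C)/N=C/C1=C(C)C=C(CC(C)CO[Si](C)(C)C(C)(C)C)[C@@H](C(C)=O)[C@@H]1/C=C(\C)[C@](C)(/C=C/CO[Si](c2ccccc2)(c2ccccc2)C(C)(C)C)CO[Si](c2ccccc2)(c2ccccc2)C(C)(C)C | intermediate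
24 | 1-[(1S,6S)-5-[(E)-(2,2-dimethylhydrazinylidene)methyl]-2-(3-hydroxy-2-methylpropyl)-4-methyl-6-Q-cyclohexa-2,4-dien-1-yl]ethan-1-one | CN(C)/N=C/C1=C(C)C=C(CC(C)CO)[C@@H](C(C)=O)[C@@H]1/C=C(\C)[C@](C)(/C=C/CO[Si](c2ccccc2)(c2ccccc2)C(C)(C)C)CO[Si](c2ccccc2)(c2ccccc2)C(C)(C)C | intermediate
25 | 3-[(5S,6S)-6-acetyl-4-[(E)-(2,2-dimethylhydrazinylidene)methyl]-3-methyl-5-Q-cyclohexa-1,3-dien-1-yl]-2-methylpropanal | CN(C)/N=C/C1=C(C)C=C(CC(C)C=O)[C@@H](C(C)=O)[C@@H]1/C=C(\C)[C@](C)(/C=C/CO[Si](c2ccccc2)(c2ccccc2)C(C)(C)C)CO[Si](c2ccccc2)(c2ccccc2)C(C)(C)C | intermediate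
26 | (1S,8aS)-2-[(E)-(2,2-dimethylhydrazinylidene)methyl]-8-hydroxy-3,6,8-trimethyl-1-Q-5,6,8,8a-tetrahydronaphthalen-7(1H)-one (isomers at C6, C8) | CN(C)/N=C/C1=C(C)C=C2CC(C)C(=O)C(C)(O)[C@H]2[C@@H]1/C=C(\C)[C@](C)(/C=C/CO[Si](c3ccccc3)(c3ccccc3)C(C)(C)C)CO[Si](c3ccccc3)(c3ccccc3)C(C)(C)C | intermediate
27 | (1S,8aR)-2-[(E)-(2,2-dimethylhydrazinylidene)methyl]-3,6,8-trimethyl-1-Q-5,6,8,8a-tetrahydronaphthalen-7(1H)-one (epimers at C6, C8) | CN(C)/N=C/C1=C(C)C=C2CC(C)C(=O)C(C)[C@H]2[C@@H]1/C=C(\C)[C@](C)(/C=C/CO[Si](c3ccccc3)(c3ccccc3)C(C)(C)C)CO[Si](c3ccccc3)(c3ccccc3)C(C)(C)C | intermediate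
28 | (1S,6S,8R,8aR)-2-[(E)-(2,2-dimethylhydrazinylidene)methyl]-3,6,8-trimethyl-1-Q-5,6,8,8a-tetrahydronaphthalen-7(1H)-one | CN(C)/N=C/C1=C(C)C=C2C[C@H](C)C(=O)[C@H](C)[C@H]2[C@@H]1/C=C(\C)[C@](C)(/C=C/CO[Si](c3ccccc3)(c3ccccc3)C(C)(C)C)CO[Si](c3ccccc3)(c3ccccc3)C(C)(C)C | intermediate
29 | (1S,6S,8R,8aR)-3,6,8-trimethyl-7-oxo-1-Q-1,5,6,7,8,8a-hexahydronaphthalene-2-carbaldehyde | O=CC1=C(C)C=C2C[C@H](C)C(=O)[C@H](C)[C@H]2[C@@H]1/C=C(\C)[C@](C)(/C=C/CO[Si](c3ccccc3)(c3ccccc3)C(C)(C)C)CO[Si](c3ccccc3)(c3ccccc3)C(C)(C)C | intermediate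
30 | (1S,6S,8R,8aR)-2-(2-methoxyprop-1-en-1-yl)-3,6,8-trimethyl-1-Q-5,6,8,8a-tetrahydronaphthalen-7(1H)-one | COC(C)=CC1=C(C)C=C2C[C@H](C)C(=O)[C@H](C)[C@H]2[C@@H]1/C=C(\C)[C@](C)(/C=C/CO[Si](c3ccccc3)(c3ccccc3)C(C)(C)C)CO[Si](c3ccccc3)(c3ccccc3)C(C)(C)C | intermediate
31 | enol ether diol (30 without the two silyl groups) | COC(C)=CC1=C(C)C=C2C[C@H](C)C(=O)[C@H](C)[C@H]2[C@@H]1/C=C(\C)[C@](C)(/C=C/CO)CO | intermediate
32 | (1S,6S,8R,8aR)-1-[(1E,3S,4E)-6-hydroxy-3-(hydroxymethyl)-2,3-dimethylhexa-1,4-dien-1-yl]-3,6,8-trimethyl-2-(2-oxopropyl)-5,6,8,8a-tetrahydronaphthalen-7(1H)-one | CC(=O)CC1=C(C)C=C2C[C@H](C)C(=O)[C@H](C)[C@H]2[C@@H]1/C=C(\C)[C@](C)(/C=C/CO)CO | intermediate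
33 | (2E,4S,5E)-4-(hydroxymethyl)-4,5-dimethyl-6-[(1S,6S,8R,8aR)-3,6,8-trimethyl-7-oxo-2-(2-oxopropyl)-1,5,6,7,8,8a-hexahydronaphthalen-1-yl]hexa-2,5-dienal | CC(=O)CC1=C(C)C=C2C[C@H](C)C(=O)[C@H](C)[C@H]2[C@@H]1/C=C(\C)[C@](C)(/C=C/C=O)CO | intermediate
34 | (2E,4S,5E)-4-(hydroxymethyl)-4,5-dimethyl-6-[(1S,6S,8R,8aR)-3,6,8-trimethyl-7-oxo-2-(2-oxopropyl)-1,5,6,7,8,8a-hexahydronaphthalen-1-yl]hexa-2,5-dienoic acid | CC(=O)CC1=C(C)C=C2C[C@H](C)C(=O)[C@H](C)[C@H]2[C@@H]1/C=C(\C)[C@](C)(/C=C/C(=O)O)CO | target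

**Count and risks**

Total step count: 23. Longest linear sequence: 17 steps (12 → 34: steps 7–13, then 14–23).

Steps most likely to fail:

1. Step 14. The alkenyllithium may be consumed by deprotonation of the chromium-acidified benzylic methyl or methylene groups instead of adding to the ring, or the acyl group may migrate with poor regiocontrol. Fallback: the methyl group is introduced after the dearomatisation. Setting out from 8, the aryllithium is quenched with C2Cl6 instead of iodomethane to give the ortho-chloro aminal complex F1, which is hydrolysed to the planar-chiral 2-chloro aldehyde complex F2 and converted with 1,1-dimethylhydrazine into the chloro hydrazone complex F3, which has no lateral C–H next to the directing group. The same addition of 21 and MeI/CO trapping should give the 3-chloro diene F4, and Negishi coupling (MeZnCl, Pd(P(t-Bu)3)2, THF) on this vinylogous imidoyl chloride installs the methyl group and comes back to the route at 23.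

2. Step 17. Enolisation at C8a by the amine base may lead to aldol closure or to migration of the ring-A double bonds into conjugation with the acetyl group faster than the carbene turns over. Fallback: the same C7–C8 bond is made reductively under non-basic conditions. Setting out from 25, SmI2 (2.2 equiv, THF/t-BuOH, −78 °C) effects a ketyl–carbonyl pinacol cyclisation to the C7,C8-diol F5, and oxidation of its secondary carbinol (SO3·pyridine, DMSO, i-Pr2NEt, 0 °C) comes back to the route at 26.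

3. Step 20. Olefination of the hindered, tetrasubstituted dienal may be slow and accompanied by enolisation, and the later protonation of the dienyl enol ether may occur at a remote carbon and give a conjugated ketone. Fallback: the two carbons are added as an acyl-anion equivalent and the extra oxygen is removed reductively. Setting out from 29, 1-ethoxyvinyllithium (ethyl vinyl ether, t-BuLi) with CeCl3 in THF at −78 °C adds to the aldehyde to give the ethoxyvinyl carbinol F6; HF·pyridine followed by aqueous oxalic acid gives the α-hydroxy ketone diol F7; SmI2 (THF/MeOH, −78 °C) then cleaves the dienylic C–O bond, and α-protonation of the samarium dienolate comes back to the route at 32.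

Further compounds
F1 | step 14 | ortho-chloro aminal chromium complex | Clc1cc(CC(C)CO[Si](C)(C)C(C)(C)C)ccc1C1N(C)C2CCCCC2N1C.O=C=[Cr](=C=O)=C=O
F2 | step 14 | tricarbonyl{η6-2-chloro-4-[3-(TBS-oxy)-2-methylpropyl]benzaldehyde}chromium (planar-chiral) | Clc1cc(CC(C)CO[Si](C)(C)C(C)(C)C)ccc1C=O.O=C=[Cr](=C=O)=C=O
F3 | step 14 | N,N-dimethylhydrazone of F2 (chromium complex) | CN(C)/N=C/c1ccc(CC(C)CO[Si](C)(C)C(C)(C)C)cc1Cl.O=C=[Cr](=C=O)=C=O
F4 | step 14 | 1-[(1S,6S)-2-[3-(TBS-oxy)-2-methylpropyl]-4-chloro-5-[(E)-(2,2-dimethylhydrazinylidene)methyl]-6-Q-cyclohexa-2,4-dien-1-yl]ethan-1-one | CN(C)/N=C/C1=C(Cl)C=C(CC(C)CO[Si](C)(C)C(C)(C)C)[C@@H](C(C)=O)[C@@H]1/C=C(\C)[C@](C)(/C=C/CO[Si](c2ccccc2)(c2ccccc2)C(C)(C)C)CO[Si](c2ccccc2)(c2ccccc2)C(C)(C)C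
F5 | step 17 | (1S,8aS)-2-[(E)-(2,2-dimethylhydrazinylidene)methyl]-3,6,8-trimethyl-1-Q-1,5,6,7,8,8a-hexahydronaphthalene-7,8-diol (isomers at C6, C7, C8) | CN(C)/N=C/C1=C(C)C=C2CC(C)C(O)C(C)(O)[C@H]2[C@@H]1/C=C(\C)[C@](C)(/C=C/CO[Si](c3ccccc3)(c3ccccc3)C(C)(C)C)CO[Si](c3ccccc3)(c3ccccc3)C(C)(C)C
F6 | step 20 | (1S,6S,8R,8aR)-2-(2-ethoxy-1-hydroxyprop-2-en-1-yl)-3,6,8-trimethyl-1-Q-5,6,8,8a-tetrahydronaphthalen-7(1H)-one (carbinol epimers) | CCOC(=C)C(O)C1=C(C)C=C2C[C@H](C)C(=O)[C@H](C)[C@H]2[C@@H]1/C=C(\C)[C@](C)(/C=C/CO[Si](c3ccccc3)(c3ccccc3)C(C)(C)C)CO[Si](c3ccccc3)(c3ccccc3)C(C)(C)C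
F7 | step 20 | (1S,6S,8R,8aR)-1-[(1E,3S,4E)-6-hydroxy-3-(hydroxymethyl)-2,3-dimethylhexa-1,4-dien-1-yl]-2-(1-hydroxy-2-oxopropyl)-3,6,8-trimethyl-5,6,8,8a-tetrahydronaphthalen-7(1H)-one (carbinol epimers) | CC(=O)C(O)C1=C(C)C=C2C[C@H](C)C(=O)[C@H](C)[C@H]2[C@@H]1/C=C(\C)[C@](C)(/C=C/CO)CO
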